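The numbers come from no measurement; the rest is arithmetic.

At 0 °C the number to watch is 0.654, the crossover ratio: the free incoming ligand divided by the free leaving ligand at which, at balance, complex with two exchanged equals starting complex.

| flask | starting complex | incoming ligand | leaving ligand | protic impurity | temperature | time |
|---|---|---|---|---|---|---|
| epsilon | 0.023 M | 2.00 equiv | 1.00 equiv | 0.460 mM | 0 °C | 1.5 min |
| beta | 0.023 M | 2.00 equiv | 1.00 equiv | 0.460 mM | 10 °C | 1.5 min |

    starting complex + incoming ligand ⇌ leaving ligand + complex with one exchanged (K1 = 0.65, k1 = 1.8 M⁻¹ s⁻¹, Ea1 = 43.0 kJ mol⁻¹, ΔH1 = −18.0 kJ mol⁻¹)
    complex with one exchanged + incoming ligand ⇌ leaving ligand + complex with two exchanged (K2 = 3.6, k2 = 1.3 M⁻¹ s⁻¹, Ea2 = 51.0 kJ mol⁻¹, ΔH2 = −48.0 kJ mol⁻¹)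
    protic impurity + starting complex → quenched substrate (k3 = 3.7 M⁻¹ s⁻¹, Ea3 = 38.0 kJ mol⁻¹)
    starting complex + complex with one exchanged ⇌ idle adduct, settled at all times (K4 = 23 M⁻¹, ΔH4 = −36.0 kJ mol⁻¹)
    (constants at 0 °C)

1. which of these there is most of at the end, counted by the starting complex in it, epsilon (starting complex / complex with one exchanged / complex with two exchanged)
2. which of these there is most of at the end, counted by the starting complex in it, beta (starting complex / complex with one exchanged / complex with two exchanged)
3. how much there is at the end of the one of these that leads, in percent of the starting complex charged: epsilon
4. how much there is at the end of the one of these that leads, in percent of the starting complex charged: beta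

- a species is counted by the starting complex in it: one idle adduct counts as two
- amounts and yields of complex with one exchanged count idle adduct too
- at 0 °C the constants are as listed, elsewhere as the activation energies and enthalpies make them
- in an amount of complex with one exchanged, one idle adduct counts as one complex with one exchanged

I turn the question round and ask what complex with two exchanged needs in order to lead in epsilon. At balance it stands to starting complex as the two exchange constants multiplied together, times the ligand ratio squared, so the ratio must end above 0.654. The epsilon run of 1.5 min is long against the 0.19 min forward half-life of free complex with one exchanged by the second step, with the other amounts as charged, so I reckon with balance (thermodynamic control).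

The charged ratio is 2.00, but each exchange turns one incoming ligand into one leaving ligand. Where complex with two exchanged equals starting complex, the mean is one exchange per complex, adduct aside. The charges of 2.00 equiv and 1.00 equiv then give a ratio of 0.500, which is less than the 0.654 required. So I reckon that epsilon stops short of the crossing, with starting complex ahead and the ratio somewhere between those two values.

I replace that range by its middle, 0.577. The ends of the range put starting complex at 41.2% and 52.4% before corrections, and the middle gives 46.4%. Counting the idle adduct and taking off the 2.00% that the protic impurity can remove, I commit to 41.9% for epsilon. Both exchanges give off heat, −18.0 kJ mol⁻¹ and −48.0 kJ mol⁻¹, so in beta at 10 °C both constants fall and the crossover ratio rises above 0.654, and I expect a wider lead for starting complex there.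

The forecast names starting complex at 41.7% for epsilon, close to mine, and starting complex at 49.6% for beta, where it says “The system is essentially at equilibrium”.

The simulation gives starting complex at 41.5% in epsilon and starting complex at 49.5% in beta. Left ten times as long, epsilon shows 41.0% of starting complex. Its free ligands at 1.5 min read a ratio of 0.612, below the crossover ratio of 0.654. The neighbour like epsilon but with 3.40 equiv of incoming ligand reads 0.963, above it, and there complex with two exchanged leads with 53.2% against 25.2% of starting complex.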